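**Numbering and assumption**

Ring positions follow the target throughout. C1 is the fully substituted carbinol carbon, C7 its exocyclic CH2, C2 the CH–OBz carbon, C3=C4 the alkene, and C5 and C6 the two CHOH carbons (C6 next to C1). The lactone intermediates keep these locants: C7 is the lactone carbonyl and the ring oxygen sits on C4. In sugar terms C7, C1, C6, C5, C4, C3, C2 are C1 to C7 of a D-gluco-heptonolactone. Sugar-type names of the lactones use sugar locants.

Assumption: the target SMILES is read as the (1S,2S,5R,6S) isomer in this numbering (C1–OH cis to C6–OH, C5–OH trans to C6–OH, C2–OBz cis to C7 and to C5–OH), and 1, 2, 5 and 12 are taken as purchasable.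

## Analysis of the target

Compound 14 is a cyclohex-3-ene in which every sp3 ring carbon bears oxygen. C1 carries a tertiary hydroxyl and the benzoyloxymethyl carbon C7, C2 a benzoate, and C5 and C6 free secondary hydroxyls. The four stereocentres C1, C2, C5 and C6 are related as follows: the C1 and C6 oxygens are cis, the C5 and C6 oxygens trans, and the C2 oxygen lies on the face of C7, cis to the C5 oxygen across the alkene. The sensitive features are the two benzoates, each next to a free hydroxyl and therefore prone to acyl migration under base. C2 and C5 are allylic C–O carbons, and the ring as a whole can lose its oxygens and aromatise under acid or strong base. The difficulty is twofold. C1 is a quaternary stereocentre flanked by two further stereocentres. The five oxygens must end in three different states, and the benzoates must sit on C7 and C2 only, although C2 and C5 are both secondary allylic positions that no reagent would tell apart. The feature on which the plan rests is the chain C7–C1–C6–C5–C4. It carries oxygen on C7, C1, C6 and C5 with the C5/C6 trans relation, exactly as C1 to C5 of lactone 1 do, and in 1 the ring oxygen sits on C4 while the carbonyl C7 is bonded to C1. If the two missing carbons C3 and C2 are hung on C4 as a vinyl group, the ring can close by joining C1 to C2 in a [3,3] shift that also expels the ring oxygen from C4. The C2 oxygen is the only one the sugar does not supply, so it can enter separately (as boron) and be told apart from C5 by its origin.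

## Retrosynthetic reasoning

**14 to 13.** The three free hydroxyls on C1, C5 and C6 are taken back to silyl ethers. They are removed last, under buffered acidic fluoride, because the diester next to free hydroxyls should not see base. Nothing is cut in the skeleton; the gain is that the benzoates can be installed on a compound with only two free hydroxyls.

**13 to 11 and 12.** The two ester C–O bonds at C7 and C2 are cut. In 11 these are the only free hydroxyls, so acylation with 12 needs no selectivity. This solves the C2/C5 problem: C5 stays silylated from the start of the route, while C2 appears late.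

**11 to 10.** C7 is taken back from the alcohol to the carboxylic acid level. The reason is the key step, which necessarily delivers C7 as a carboxyl group. The forward reaction is a hydride reduction that must leave silyl ethers and the alkene alone.

**10 to 9.** The C2–O bond is exchanged for a C2–B bond. Oxidation of a boronic ester goes with retention and without allylic shift, so the configuration at C2 can be set in a C–C bond-forming event and only revealed afterwards. The oxidation is placed before the hydride reduction, not after it. A strong aluminium hydride would turn the boronic ester into an allylic borohydride or borane, which can lose its position and configuration by 1,3-shift.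

**9 to 6 (through 8 and 7).** This is the strategic cut. The C1–C2 bond is broken and C4 is reconnected to the carboxyl oxygen, which turns the cyclohexene acid into the δ-lactone 6 with an (E)-borylvinyl arm on C4. The cut is made here because it is the only bond whose removal leaves a chain (C7 to C4) identical in oxygenation and configuration to 1. It also places the new quaternary centre C1 and the new centre C2 under the control of one concerted transition state. Cutting C2–C3 or C3=C4 instead (aldol, metathesis) would leave C1 to be made by an intermolecular addition with no such control. The forward reaction must enolise the lactone at C1, trap the enolate on oxygen (7), and let the [3,3] shift form C1–C2 through the only geometry the ring allows.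

**6 to 4 and 5.** The C3=C2 alkene is cut into the aldehyde 4 (C3) and the one-carbon boron reagent 5 (C2). The forward reaction has to be non-basic, because 4 is an α-oxygenated aldehyde in a lactone, and it has to give the (E)-alkene cleanly, because the alkene geometry becomes the C2 configuration. A chromium-mediated olefination meets both demands.

**4 to 3, and 3 to 1 and 2.** The aldehyde is traced to the primary silyl ether of 3, which can be oxidised directly while the secondary silyl ethers stay. 3 is the per-silylated form of 1, made with 2. Using one silyl group for all four hydroxyls of 1 avoids any differentiation step.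

## Alternatives that were turned down

**Alternative 1:** The disconnection cuts C1–C6 and C4–C5. The ring falls apart into 3-hydroxy-2-pyrone A1, which brings C7 (its carbonyl) and C1 to C4, and (E)-hex-3-ene-2,5-dione A2, which brings C5 and C6, each with an acetyl group as a masked hydroxyl. In the forward key step a chiral amine base converts A1 into its oxido-diene and steers the [4+2] addition to A2. The lactone bridge is kept, giving the bicyclic lactone A3 with the C6 acetyl turned towards the alkene and the C5 acetyl towards the bridge.

- For it: one catalytic step makes the ring, the quaternary carbinol C1 and three more stereocentres from two flat, cheap partners. The trans C5/C6 relation comes from the alkene geometry of A2, and C6 has the right relation to C1.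
- Against it: in A3 the alkene is at C2=C3 and the bridging oxygen on C4, each one position away from where 14 needs them. After the bridge is opened, an allylic oxygen has to be transposed from C4 to C2. The facial sense would be right, but the shift is an equilibrium between two secondary allylic positions with no clear bias. Both acetyl groups must undergo Baeyer–Villiger oxidation next to an alkene, and the resulting acetates must later be removed in the presence of two benzoates.
- Comparison: on convergence and on using a catalyst in place of a chiral starting material this plan is the stronger one. The chosen route offers instead that four of the five oxygens are on the right carbons from the first step, that nothing has to be transposed or unmasked, and that the spectator groups are silyl ethers, which are orthogonal to benzoates.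

**Alternative 2:** The disconnection cuts C1–C2 and C5–C6, giving (1E,3E)-buta-1,3-diene-1,4-diyl diacetate A4 (C2 to C5) and methyl 2-oxo-1,3-dioxole-4-carboxylate A5 (C7, C1, C6). In the forward key step a chiral oxazaborolidinium Lewis acid binds the ester of A5, and a [4+2] addition with the ester endo gives the carbonate A6, with the two acetates cis to each other and trans to the carbonate.

- For it: this is the most economical construction on paper. All four stereocentres, all five oxygens and the alkene position arise in one catalytic step, and the route would be shorter than the chosen one.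
- Against it: both partners are deactivated. In A5 the ester acceptor is opposed by two oxygen donors on a trisubstituted alkene, A4 is a sluggish diene, and an ester is the weakest carbonyl class for this kind of Lewis acid. The forcing conditions that would be needed are those under which catalyst control and the ester-endo preference fade. After the cycloaddition C2 and C5 carry the same acetate and are both secondary allylic, yet one must become a benzoate and the other a free hydroxyl. The ester must also be reduced to C7 in the presence of acetates and a carbonate.
- Comparison: this plan is stronger in step count and in setting stereocentres catalytically. The chosen route offers a built-in distinction between C2 and C5 (one from boron, one from the sugar) and a key step whose geometry is enforced by a ring and not by a catalyst.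

**Alternative 3:** The disconnection removes the C5–O and C6–O bonds (as an epoxide) and traces the ring to an arene. 4-Hydroxybenzyl benzoate A7 is oxidised anodically in aqueous medium to the p-quinol A8, which has C1, its hydroxyl and the C7 benzoate in place but no stereocentre. In the forward key step a chiral primary-amine salt with a peroxide selects one of the two enantiotopic enone arms and epoxidises it on the face of the tertiary hydroxyl, giving the epoxy enone A9.

- For it: two steps from a cheap arene reach an enantioenriched intermediate that holds C1, the finished C7 benzoate and the C6 oxygen cis to the C1 hydroxyl. No protecting group and no stoichiometric metal is needed.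
- Against it: from A9 every remaining ring carbon still has to change oxidation state, each time with its own selectivity. The second enone must be oxidised at C2/C3 on the face opposite to the first epoxide and then transposed (Wharton type) to bring oxygen to C2 and the alkene to C3=C4, under nucleophilic basic conditions that endanger the benzoate and the epoxide. The epoxide must be opened at C5 only, with inversion. The C2 hydroxyl must be benzoylated beside free C5 and C6 hydroxyls. Epoxyquinols tend to aromatise or dimerise under base, and the hydroxyl-directed facial selectivity of the epoxidation is an assumption.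
- Comparison: this plan is stronger on starting-material cost and on the early presence of the C7 benzoate. The chosen route offers C5, C6 and the sense of C1 from one chiral-pool compound and a single concerted step, instead of three separate face-selective oxidations.

Key step: step 4

## Route

Step 1
Reactants: 1 D-glucono-1,5-lactone; 2 chlorotriethylsilane
Product: 3 2,3,4,6-tetrakis-O-(triethylsilyl)-D-glucono-1,5-lactone
Conditions: Et3SiCl (5 equiv), imidazole, DMF, 0 °C to rt
Reagents that add atoms: chlorotriethylsilane (2), CC[Si](Cl)(CC)CC
Why: Exhaustive O-silylation of a polyol with a silyl chloride and imidazole; all four hydroxyls are primary or secondary, the medium is not nucleophilic enough to open the lactone, and no stereocentre is touched.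

Step 2
Reactants: 3 2,3,4,6-tetrakis-O-(triethylsilyl)-D-glucono-1,5-lactone
Product: 4 2,3,4-tris-O-(triethylsilyl)-D-glucono-1,5-lactone oxidised at sugar C6 to the aldehyde (6-aldehydo lactone; CHO on the ring carbon C4 of the target numbering)
Conditions: (COCl)2, DMSO, CH2Cl2, −78 °C, then −40 °C; Et3N, −78 to 0 °C; used crude
Reagents that add atoms: none
Why: Swern oxidation run directly on the silyl ether: the chlorosulfonium salt attacks only the unhindered primary O–SiEt3 group, releases Et3SiCl and forms the alkoxysulfonium ion that the amine collapses to the aldehyde, a known selectivity of primary over secondary triethylsilyl ethers. The α-carbon C4 should keep its configuration if the amine stage is kept cold and 4 is used at once.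

Step 3
Reactants: 4 6-aldehydo-2,3,4-tris-O-(triethylsilyl)-D-glucono-1,5-lactone; 5 2-(dichloromethyl)-4,4,5,5-tetramethyl-1,3,2-dioxaborolane
Product: 6 6,7-dideoxy-7-(4,4,5,5-tetramethyl-1,3,2-dioxaborolan-2-yl)-2,3,4-tris-O-(triethylsilyl)-D-gluco-hept-6(E)-enono-1,5-lactone
Conditions: CrCl2 (8 equiv), LiI (4 equiv), 5 (2 equiv), THF, rt
Reagents that add atoms: 2-(dichloromethyl)-4,4,5,5-tetramethyl-1,3,2-dioxaborolane (5), ClC(Cl)B1OC(C)(C)C(C)(C)O1
Why: Takai olefination in its boron version: divalent chromium reduces the gem-dihalide to a gem-dichromium species that adds to the aldehyde and eliminates anti, which gives the (E)-alkenylboronate. The reagent is not basic, so the lactone, the silyl ethers and the α-stereocentre C4 should survive.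

Step 4
Reactants: 6 6,7-dideoxy-7-(4,4,5,5-tetramethyl-1,3,2-dioxaborolan-2-yl)-2,3,4-tris-O-(triethylsilyl)-D-gluco-hept-6(E)-enono-1,5-lactone
Product: 9 (1R,2S,5R,6S)-2-(4,4,5,5-tetramethyl-1,3,2-dioxaborolan-2-yl)-1,5,6-tris(triethylsilyloxy)cyclohex-3-ene-1-carboxylic acid, via trimethylsilyl ketene acetal 7 (not isolated), via trimethylsilyl ester 8 (not isolated)
Conditions: LiN(SiMe3)2 (1.5 equiv), Me3SiCl/Et3N (premixed), THF, −78 °C; to rt, then toluene, 80 °C; pH 7 buffer work-up
Reagents that add atoms: none
Why: Proposed new method: an Ireland–Claisen ring contraction has not been run on a lactone whose alkenyl arm ends in a boronate; the closest known reaction types are the boat-type Ireland–Claisen ring contraction of δ-lactones that carry an alkenyl group on the carbinol carbon (giving cyclohex-3-enecarboxylic acids) and the Ireland–Claisen rearrangement of acyclic (E)-3-borylallyl esters (giving α-substituted allylboronates), and the boronate should act as a spectator because it is tricoordinate, not conjugated with the reacting ketene acetal and shielded by the pinacol methyl groups. LiN(SiMe3)2 removes the hydrogen on C1 (sugar C2), the only C–H α to a carbonyl, with Me3SiCl already present, so the enolate is O-silylated to the cyclic ketene acetal 7 before it can expel the C6 silyloxy group or add to boron. On warming, the array C1=C7–O–C4–C3=C2 of 7 undergoes a concerted suprafacial [3,3] shift that forms C1–C2, breaks O–C4 and creates C3=C4, giving the silyl ester 8, which the aqueous work-up hydrolyses to 9. The cyclohexene is closed by this sigmatropic ring contraction itself and not by an ionic cyclisation: C1 and C4 are tied by the two-carbon bridge C6–C5, so the only attainable geometry is a bicyclo[2.2.2]octane-like boat, and such a boat can deliver only a cis ring alkene. The configuration of C1 is dictated by the lactone stereocentre C4: the alkenyl arm stands on the ring face that also carries the C6 oxygen and can reach only that face of the ketene acetal, which leaves the C1 oxygen cis to the C6 oxygen and the carboxyl carbon C7 on the opposite side of the new ring. The configuration of C2 follows from the alkene geometry, since in the boat the (E)-substituent ends on the ring face of C7 (trans to the C1 oxygen), so a geometrically pure (E)-boronate is the one selectivity the substrate has to bring. C4 is given up as a stereocentre and C5 and C6 are not touched, so 9 should form as one diastereomer and one enantiomer. The chemoselectivity needed (rearrangement ahead of β-elimination, survival of boron) rests on the in-flask silylation, on the hindered amide base, and on the bulky vicinal trans silyl ethers, which favour the conformer with the arm axial.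

Step 5
Reactants: 9 (1R,2S,5R,6S)-2-(4,4,5,5-tetramethyl-1,3,2-dioxaborolan-2-yl)-1,5,6-tris(triethylsilyloxy)cyclohex-3-ene-1-carboxylic acid
Product: 10 (1R,2S,5R,6S)-2-hydroxy-1,5,6-tris(triethylsilyloxy)cyclohex-3-ene-1-carboxylic acid
Conditions: NaBO3·4H2O, THF/H2O, rt; NaH2PO4 work-up
Reagents that add atoms: sodium perborate (used as the tetrahydrate), [Na+].[Na+].O[B-]1(O)OO[B-](O)(O)OO1
Why: Oxidation of a boronic ester by 1,2-shift of carbon from boron to peroxide oxygen, which goes with retention and without allylic transposition, so the C2 oxygen appears on the face the boron occupied (cis to C7). The mildly basic perborate should spare the silyl ethers, and the step precedes the hydride reduction because LiAlH4 would convert the boronate into an allylic borohydride prone to 1,3-shift.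

Step 6
Reactants: 10 (1R,2S,5R,6S)-2-hydroxy-1,5,6-tris(triethylsilyloxy)cyclohex-3-ene-1-carboxylic acid
Product: 11 (1R,2S,5R,6S)-1-(hydroxymethyl)-1,5,6-tris(triethylsilyloxy)cyclohex-3-en-2-ol (locants of the target numbering)
Conditions: LiAlH4, THF, 0 °C to rt; aq. potassium sodium tartrate work-up
Reagents that add atoms: none
Why: Hydride reduction of a carboxylic acid to the primary alcohol; silyl ethers, the isolated ring alkene and the allylic alkoxide are inert to LiAlH4 at this temperature, and no stereocentre is involved.

Step 7
Reactants: 11 (1R,2S,5R,6S)-1-(hydroxymethyl)-1,5,6-tris(triethylsilyloxy)cyclohex-3-en-2-ol; 12 benzoyl chloride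
Product: 13 [(1R,2S,5R,6S)-2-(benzoyloxy)-1,5,6-tris(triethylsilyloxy)cyclohex-3-en-1-yl]methyl benzoate
Conditions: BzCl (3 equiv), pyridine, DMAP (cat.), CH2Cl2, 0 °C to rt
Reagents that add atoms: benzoyl chloride (12), O=C(Cl)c1ccccc1
Why: Nucleophile-catalysed acylation of the only two free hydroxyls, the primary one on C7 and the secondary allylic one on C2; the other three oxygens are silyl ethers, so no selectivity is asked for and C2 keeps its configuration.

Step 8
Reactants: 13 [(1R,2S,5R,6S)-2-(benzoyloxy)-1,5,6-tris(triethylsilyloxy)cyclohex-3-en-1-yl]methyl benzoate
Product: 14 [(1S,2S,5R,6S)-2-(benzoyloxy)-1,5,6-trihydroxycyclohex-3-en-1-yl]methyl benzoate (CNP0141358.1)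
Conditions: HF·pyridine, pyridine, THF, 0 °C to rt
Reagents that add atoms: none
Why: Fluoride-driven Si–O cleavage under buffered, weakly acidic conditions, which remove secondary and tertiary triethylsilyl ethers but should neither hydrolyse nor shift the benzoates as a basic fluoride source might. The change of the C1 descriptor from R to S is a priority effect only.

## Compound list

1 | D-glucono-1,5-lactone | OC[C@H]1OC(=O)[C@H](O)[C@@H](O)[C@@H]1O | starting material
2 | chlorotriethylsilane | CC[Si](Cl)(CC)CC | starting material
3 | 2,3,4,6-tetrakis-O-(triethylsilyl)-D-glucono-1,5-lactone | CC[Si](CC)(CC)OC[C@H]1OC(=O)[C@H](O[Si](CC)(CC)CC)[C@@H](O[Si](CC)(CC)CC)[C@@H]1O[Si](CC)(CC)CC | intermediate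
4 | 6-aldehydo-2,3,4-tris-O-(triethylsilyl)-D-glucono-1,5-lactone (sugar C6 is CHO) | O=C[C@H]1OC(=O)[C@H](O[Si](CC)(CC)CC)[C@@H](O[Si](CC)(CC)CC)[C@@H]1O[Si](CC)(CC)CC | intermediate
5 | 2-(dichloromethyl)-4,4,5,5-tetramethyl-1,3,2-dioxaborolane | ClC(Cl)B1OC(C)(C)C(C)(C)O1 | starting material
6 | 6,7-dideoxy-7-(4,4,5,5-tetramethyl-1,3,2-dioxaborolan-2-yl)-2,3,4-tris-O-(triethylsilyl)-D-gluco-hept-6(E)-enono-1,5-lactone | [C@@H]1(/C=C/B2OC(C)(C)C(C)(C)O2)[C@@H](O[Si](CC)(CC)CC)[C@H](O[Si](CC)(CC)CC)[C@@H](O[Si](CC)(CC)CC)C(=O)O1 | intermediate
7 | trimethylsilyl ketene acetal of 6: 2-[(E)-2-(pinacolboryl)vinyl]-3,4,5-tris(triethylsilyloxy)-6-(trimethylsilyloxy)-3,4-dihydro-2H-pyran, stereocentres as in 6 | C[Si](C)(C)OC1=C(O[Si](CC)(CC)CC)[C@@H](O[Si](CC)(CC)CC)[C@H](O[Si](CC)(CC)CC)[C@@H](/C=C/B2OC(C)(C)C(C)(C)O2)O1 | intermediate (not isolated)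
8 | trimethylsilyl (1R,2S,5R,6S)-2-(4,4,5,5-tetramethyl-1,3,2-dioxaborolan-2-yl)-1,5,6-tris(triethylsilyloxy)cyclohex-3-ene-1-carboxylate | C[Si](C)(C)OC(=O)[C@@]1(O[Si](CC)(CC)CC)[C@@H](B2OC(C)(C)C(C)(C)O2)C=C[C@@H](O[Si](CC)(CC)CC)[C@@H]1O[Si](CC)(CC)CC | intermediate (not isolated)
9 | (1R,2S,5R,6S)-2-(4,4,5,5-tetramethyl-1,3,2-dioxaborolan-2-yl)-1,5,6-tris(triethylsilyloxy)cyclohex-3-ene-1-carboxylic acid (boron cis to carboxyl) | OC(=O)[C@@]1(O[Si](CC)(CC)CC)[C@@H](B2OC(C)(C)C(C)(C)O2)C=C[C@@H](O[Si](CC)(CC)CC)[C@@H]1O[Si](CC)(CC)CC | intermediate
10 | (1R,2S,5R,6S)-2-hydroxy-1,5,6-tris(triethylsilyloxy)cyclohex-3-ene-1-carboxylic acid | OC(=O)[C@@]1(O[Si](CC)(CC)CC)[C@@H](O)C=C[C@@H](O[Si](CC)(CC)CC)[C@@H]1O[Si](CC)(CC)CC | intermediate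
11 | (1R,2S,5R,6S)-1-(hydroxymethyl)-1,5,6-tris(triethylsilyloxy)cyclohex-3-en-2-ol (target locants) | OC[C@@]1(O[Si](CC)(CC)CC)[C@@H](O)C=C[C@@H](O[Si](CC)(CC)CC)[C@@H]1O[Si](CC)(CC)CC | intermediate
12 | benzoyl chloride | O=C(Cl)c1ccccc1 | starting material
13 | [(1R,2S,5R,6S)-2-(benzoyloxy)-1,5,6-tris(triethylsilyloxy)cyclohex-3-en-1-yl]methyl benzoate | O=C(OC[C@@]1(O[Si](CC)(CC)CC)[C@@H](OC(=O)c2ccccc2)C=C[C@@H](O[Si](CC)(CC)CC)[C@@H]1O[Si](CC)(CC)CC)c1ccccc1 | intermediate
14 | [(1S,2S,5R,6S)-2-(benzoyloxy)-1,5,6-trihydroxycyclohex-3-en-1-yl]methyl benzoate | O=C(OC[C@@]1(O)[C@@H](OC(=O)c2ccccc2)C=C[C@@H](O)[C@@H]1O)c1ccccc1 | target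

## Step count and least certain steps

Total step count: 8. Longest linear sequence: 8 steps (1 to 14). The route is linear; 2, 5 and 12 are bought.

**Step 4 (key step, Proposed new method).**
- What may go wrong:
  - The lactone enolate may lose the C6 silyloxy group by β-elimination before it is silylated.
  - The amide base may add to boron, and a tetracoordinate allylic boron in 8 could then eliminate towards the C1 or C5 silyloxy group.
  - The boat may be reached too slowly, because the arm and two silyloxy groups must all turn axial.
- First adjustment inside the step: enolisation without a free enolate, using Et3SiOTf/Et3N.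
- Fallback (sets out from 6, returns at 11): the oxygen is put on the alkene before the rearrangement instead of after it. A copper-mediated oxidative coupling of the Chan–Lam type (Cu(OAc)2, Et3N, air, excess 4-methoxybenzyl alcohol, CH2Cl2, rt) replaces boron by an ether oxygen with retention of alkene geometry. This should give 6,7-dideoxy-7-[(4-methoxybenzyl)oxy]-2,3,4-tris-O-(triethylsilyl)-D-gluco-hept-6(E)-enono-1,5-lactone F1. F1 is carried through the Ireland–Claisen ring contraction under the conditions of step 4. The arm is now a plain enol ether that neither base nor heat can attack, and a donor on the alkene terminus is known to speed Claisen rearrangements. The product should be (1R,2S,5R,6S)-2-[(4-methoxybenzyl)oxy]-1,5,6-tris(triethylsilyloxy)cyclohex-3-ene-1-carboxylic acid F2, with the ether oxygen where the boron of 9 stood. LiAlH4 in THF reduces F2 to [2-[(4-methoxybenzyl)oxy]-1,5,6-tris(triethylsilyloxy)cyclohex-3-en-1-yl]methanol F3 (configuration as in 11). DDQ in CH2Cl2 over pH 7 buffer then removes the benzylic ether to give 11.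

**Step 2.**
- What may go wrong: incomplete in-flask cleavage of the primary silyl ether, or loss of a secondary one while the mixture is warmed; epimerisation at C4 or β-elimination of the C5 silyloxy group from the aldehyde during the amine stage.
- Fallback (sets out from 3, returns at 4): cleavage and oxidation are separated and the amine base is avoided. AcOH/THF/H2O at 0 °C removes only the primary silyl ether to give 2,3,4-tris-O-(triethylsilyl)-D-glucono-1,5-lactone F4. F4 is oxidised with Dess–Martin periodinane buffered with NaHCO3 in CH2Cl2 to 4.

**Step 3.**
- What may go wrong: erosion of the (E)-geometry with the boron-bearing chromium reagent, which would pass directly into the C2 configuration; slow addition to the hindered, doubly α,β-oxygenated aldehyde, giving it time to epimerise or eliminate on the Lewis-acidic chromium salts; loss of boron during the aqueous work-up.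
- Fallback (sets out from 4, returns at 6): the alkene and the C–B bond are made in separate steps. Takai iodo-olefination (CHI3, CrCl2, THF, 0 °C), the fastest and most (E)-selective member of this reaction family, gives 6,7-dideoxy-7-iodo-2,3,4-tris-O-(triethylsilyl)-D-gluco-hept-6(E)-enono-1,5-lactone F5. Miyaura borylation (B2pin2, PdCl2(dppf), KOPh, toluene, 50 °C), which keeps the alkene geometry, converts F5 into 6.

**Step 6.**
- What may go wrong: sluggish reduction of the hindered, fully α-substituted carboxylate, so that warming is needed; under those conditions a triethylsilyl group may migrate from the tertiary C1 oxygen to the new C7 or the C2 alkoxide, or be cleaved; the β-hydroxy carboxylate of 10 may also suffer under the preceding basic oxidation.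
- Fallback (sets out from 9, returns at 11): the reduction is done first, on a neutral ester at low temperature, and the oxidation last. Me3SiCHN2 in toluene/MeOH converts 9 into methyl (1R,2S,5R,6S)-2-(4,4,5,5-tetramethyl-1,3,2-dioxaborolan-2-yl)-1,5,6-tris(triethylsilyloxy)cyclohex-3-ene-1-carboxylate F6. i-Bu2AlH in CH2Cl2 at −78 to 0 °C, which normally leaves boronic esters untouched, reduces F6 to [2-(4,4,5,5-tetramethyl-1,3,2-dioxaborolan-2-yl)-1,5,6-tris(triethylsilyloxy)cyclohex-3-en-1-yl]methanol F7 (configuration as in 9). NaBO3·4H2O in THF/H2O then oxidises the C–B bond with retention to give 11.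

## Further compounds

F1 | step 4 | 6,7-dideoxy-7-[(4-methoxybenzyl)oxy]-2,3,4-tris-O-(triethylsilyl)-D-gluco-hept-6(E)-enono-1,5-lactone | COc1ccc(CO/C=C/[C@H]2OC(=O)[C@H](O[Si](CC)(CC)CC)[C@@H](O[Si](CC)(CC)CC)[C@@H]2O[Si](CC)(CC)CC)cc1
F2 | step 4 | (1R,2S,5R,6S)-2-[(4-methoxybenzyl)oxy]-1,5,6-tris(triethylsilyloxy)cyclohex-3-ene-1-carboxylic acid | OC(=O)[C@@]1(O[Si](CC)(CC)CC)[C@@H](OCc2ccc(OC)cc2)C=C[C@@H](O[Si](CC)(CC)CC)[C@@H]1O[Si](CC)(CC)CC
F3 | step 4 | [2-[(4-methoxybenzyl)oxy]-1,5,6-tris(triethylsilyloxy)cyclohex-3-en-1-yl]methanol (configuration as in 11) | OC[C@@]1(O[Si](CC)(CC)CC)[C@@H](OCc2ccc(OC)cc2)C=C[C@@H](O[Si](CC)(CC)CC)[C@@H]1O[Si](CC)(CC)CC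
F4 | step 2 | 2,3,4-tris-O-(triethylsilyl)-D-glucono-1,5-lactone | OC[C@H]1OC(=O)[C@H](O[Si](CC)(CC)CC)[C@@H](O[Si](CC)(CC)CC)[C@@H]1O[Si](CC)(CC)CC
F5 | step 3 | 6,7-dideoxy-7-iodo-2,3,4-tris-O-(triethylsilyl)-D-gluco-hept-6(E)-enono-1,5-lactone | I/C=C/[C@H]1OC(=O)[C@H](O[Si](CC)(CC)CC)[C@@H](O[Si](CC)(CC)CC)[C@@H]1O[Si](CC)(CC)CC
F6 | step 6 | methyl (1R,2S,5R,6S)-2-(4,4,5,5-tetramethyl-1,3,2-dioxaborolan-2-yl)-1,5,6-tris(triethylsilyloxy)cyclohex-3-ene-1-carboxylate | COC(=O)[C@@]1(O[Si](CC)(CC)CC)[C@@H](B2OC(C)(C)C(C)(C)O2)C=C[C@@H](O[Si](CC)(CC)CC)[C@@H]1O[Si](CC)(CC)CC
F7 | step 6 | [2-(4,4,5,5-tetramethyl-1,3,2-dioxaborolan-2-yl)-1,5,6-tris(triethylsilyloxy)cyclohex-3-en-1-yl]methanol (configuration as in 9) | OC[C@@]1(O[Si](CC)(CC)CC)[C@@H](B2OC(C)(C)C(C)(C)O2)C=C[C@@H](O[Si](CC)(CC)CC)[C@@H]1O[Si](CC)(CC)CC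
A1 | alternative 1 | 3-hydroxy-2H-pyran-2-one | O=C1OC=CC=C1O
A2 | alternative 1 | (E)-hex-3-ene-2,5-dione | CC(=O)/C=C/C(C)=O
A3 | alternative 1 | trans-7,8-diacetyl-4-hydroxy-2-oxabicyclo[2.2.2]oct-5-en-3-one (8-acetyl syn to the alkene) | O=C1[C@@]2(O)C=C[C@@H](O1)[C@@H](C(C)=O)[C@@H]2C(C)=O
A4 | alternative 2 | (1E,3E)-buta-1,3-diene-1,4-diyl diacetate | CC(=O)O/C=C/C=C/OC(C)=O
A5 | alternative 2 | methyl 2-oxo-1,3-dioxole-4-carboxylate | COC(=O)C1=COC(=O)O1
A6 | alternative 2 | methyl 2,5-diacetoxy-1,6-(carbonyldioxy)cyclohex-3-ene-1-carboxylate (carbonate trans to both acetates) | COC(=O)[C@@]1(OC(=O)O2)[C@@H](OC(C)=O)C=C[C@@H](OC(C)=O)[C@@H]12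
A7 | alternative 3 | 4-hydroxybenzyl benzoate | O=C(OCc1ccc(O)cc1)c1ccccc1
A8 | alternative 3 | (1-hydroxy-4-oxocyclohexa-2,5-dien-1-yl)methyl benzoate | O=C(OCC1(O)C=CC(=O)C=C1)c1ccccc1
A9 | alternative 3 | (5,6-epoxy-1-hydroxy-4-oxocyclohex-2-en-1-yl)methyl benzoate, epoxide syn to the hydroxyl | O=C(OC[C@@]1(O)C=CC(=O)[C@@H]2O[C@H]12)c1ccccc1
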